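3 questions are asked of this flask, and we let one quantity carry the two about excess.

- excess of left-handed product over right-handed product in the product at 5.0 min
- excess of left-handed product over right-handed product in the product at 50 min
- part of the left-handed substrate and right-handed substrate charged together that has reacted at 50 min

the same everywhere: left-handed substrate 0.74 M; right-handed substrate 0.74 M; racemization catalyst 5 mol%

| flask | coupling partner | remark | time |
|---|---|---|---|
| Friday's | 1.2 equiv | run made earlier |  |
| Monday's | 1.9 equiv | run made earlier |  |
| flask | 2.50 equiv |  | 50 min |

- Friday's (time / min: left-handed product / %, right-handed product / %, left-handed substrate / %): 10.0: 2.9, 1.1, 50.0; 20.0: 1.8, 1.9, 47.7; 30.0: 5.2, 3.2, 43.5; 40.0: 6.7, 3.9, 45.2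
- Monday's (time / min: left-handed product / %, right-handed product / %, left-handed substrate / %): 5.00: 1.8, 3.1, 50.2; 15.0: 3.9, 3.6, 45.0; 25.0: 6.2, 3.9, 44.6; 40.0: 8.2, 3.7, 40.0

(each reading ± 1 percentage point)

- coupling partner is single-handed; left-handed substrate and right-handed substrate are mirror images of each other, charged as a racemate, each of them at the stated concentration
- an excess is the difference of the two amounts in percent of their sum
- an excess is below zero if the other one leads
- the handed part of coupling partner does not stay in what it makes, so the products of the two hands are mirror images too

Our zero is the mirror case: with equal rates on both substrates the product excess is nil. The single-handed coupling partner shifts this by a rate ratio s, the selectivity factor. We read it at 40.0 min, the last time of both runs: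

s = left-handed product / right-handed product = 1.96

The starting excess, the difference of the two rates over their sum while the substrates stand equal, is then

32.4%

Each reading scatters by 1 percentage point, and the four readings used add up to 22.5%, so this value is rough.

From above: left-handed substrate is used faster, so it falls behind right-handed substrate, and racemization pulls the two back toward equality. We therefore put the excess at or below the starting excess.

From below: if each substrate ran down on its own, the ratio would fall to about s(1 − starting excess × c), with c the part reacted. Taking the rate as proportional to partner, the runs give

c = 22.7%

lower bound = 29.0%

In this flask at 5.0 min we reckon 2.27% reacted, so the early excess belongs at the top of the bracket.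

The forecast said 8%, 47% and 17%, with an excess that “rises from about zero early”, so both its excesses stand outside our bracket.

The flask gives 31.9%, 30.2% and 23.5%.

    coupling partner + right-handed substrate → right-handed product (k = 0.00220 L mol⁻¹ min⁻¹)
    2 racemization catalyst → spent catalyst B (k = 0.150 L mol⁻¹ min⁻¹)
    racemization catalyst → spent catalyst A (k = 0.0280 min⁻¹)
    coupling partner + left-handed substrate → left-handed product (k = 0.00430 L mol⁻¹ min⁻¹)
    left-handed substrate + racemization catalyst ⇌ right-handed substrate + racemization catalyst, rate k5*[racemization catalyst]*[left-handed substrate] forward; the back reaction follows from the equilibrium constant (k = 1.20 L mol⁻¹ min⁻¹)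

Over 50 min in this flask both couplings ran, taking coupling partner to 81.2% of its charge, while racemization catalyst fell from 82.7% at 5.00 min to 19.0%, beside spent catalyst A at 65.9% and spent catalyst B at 15.1%. In this flask left-handed substrate ended at 36.5% against 40.0% right-handed, and the excess stood inside the bracket.

For the neighbour flask with 1.50 equiv of partner, the same reckoning gives c = 13.6% and a bracket from 30.4% to 32.4%. That flask gives 32.1% early, 31.0% at the end and 14.8% reacted.

(The earlier runs and the new flask are calculated for an exercise; scatter was added.)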